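**Retrosynthetic overview**
1. Flavan 10 ⇐ para-quinone methide 9 ⇐ cis-flavan-4-ol 8 ⇐ flavanone 7 ⇐ chalcone 6. This is the flavonoid sequence (chalcone → flavanone → flavan-4-ol → flavan) run in one flask as a dynamic kinetic resolution, so ring closure and C2 (R) are fixed together.
2. Chalcone 6 ⇐ Claisen–Schmidt union of prenylated acetophenone 3 (ring A) with aldehyde 4 (ring B), without protecting groups.
3. Acetophenone 3 ⇐ C-prenylation of 1 with 2, the chemical counterpart of an aromatic prenyltransferase.
4. Ring order: rings A and B are bought as benzenes; the pyran ring C is the only ring made, in the last step, by oxa-Michael closure.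

Assumption: the tag [C@H] at C2 of the target SMILES is read as (2R) (priorities O1 > C1' > C3 > H), and compounds 1, 2 and 4 are bought as catalog chemicals.

**Step 1**
Reactants: 1 2',4'-dihydroxy-6'-methoxyacetophenone; 2 prenyl bromide (1-bromo-3-methylbut-2-ene)
Product: 3 1-[2,4-dihydroxy-6-methoxy-3-(3-methylbut-2-en-1-yl)phenyl]ethan-1-one
Conditions: 2 (1.0 equiv), 10% aq. KOH (2.2 equiv), 0 °C to 23 °C, 5 h; then 1 M HCl
Reagents that add atoms: none
Why: Phenoxide C-alkylation in water: the resorcinol-type dianion of 1 attacks the allylic bromide mainly through C3, the carbon flanked by both oxygens and given enol character by the chelated acetyl group (bond fixation), so the prenyl group enters between the two hydroxyls in an expected modest 30–40% yield, with the 5-prenyl, O-prenyl and bis-prenyl by-products removed by chromatography; no stereocenter is formed.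

**Step 2**
Reactants: 3 1-[2,4-dihydroxy-6-methoxy-3-(3-methylbut-2-en-1-yl)phenyl]ethan-1-one; 4 3-hydroxy-5-methoxybenzaldehyde
Product: 6 (E)-1-[2,4-dihydroxy-6-methoxy-3-(3-methylbut-2-en-1-yl)phenyl]-3-(3-hydroxy-5-methoxyphenyl)prop-2-en-1-one, via aldol adduct 5 (not isolated)
Conditions: LiN(SiMe3)2 (3.1 equiv on 3; 1.0 equiv on 4, premixed separately), THF, −78 °C to 23 °C, 16 h; then cold 1 M HCl
Reagents that add atoms: none
Why: Claisen–Schmidt aldol condensation through the lithium polyanion: the trilithio form of 3 (two phenoxides plus the methyl ketone enolate) adds to the aldehyde, whose meta-phenoxide cannot deactivate the carbonyl by resonance, and E1cB dehydration of aldolate 5 gives the conjugated (E)-enone as the thermodynamic alkene, which stays open as its polyanion until the acid quench.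

**Step 3**
Reactants: 6 (E)-1-[2,4-dihydroxy-6-methoxy-3-(3-methylbut-2-en-1-yl)phenyl]-3-(3-hydroxy-5-methoxyphenyl)prop-2-en-1-one
Product: 10 (2R)-2-(3-hydroxy-5-methoxyphenyl)-5-methoxy-8-(3-methylbut-2-en-1-yl)chroman-7-ol, via racemic flavanone 7 (not isolated), via cis-flavan-4-ol 8 (not isolated), via para-quinone methide 9 (not isolated)
Conditions: DBU (4 equiv), degassed MeCN, 23 °C, 1 h; then RuCl(p-cymene)[(R,R)-TsDPEN] (5 mol %), HCO2H (3 equiv), 40 °C, 36 h; then HCO2H (6 equiv more), 50 °C, 6 h
Reagents that add atoms: none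
Why: Proposed new method: DBU closes the chalcone by reversible intramolecular oxa-Michael addition of its only free ortho phenol (the non-enzymatic counterpart of chalcone isomerase) and keeps the enantiomers of 7 interconverting by retro-oxa-Michael opening to 6, while the (R,R)-configured Ru hydride reduces only (2R)-7 (hydride anti to the 2-aryl group, 4R sense as for aryl alkyl ketones) to cis-(2R,4R)-8, so C2 is set as R by dynamic kinetic resolution; once the medium is made acidic, the trioxygenated benzylic alcohol loses water through the 7-OH to para-quinone methide 9, which the Ru hydride reduces at C4 without touching C2 or the prenyl alkene; the closest known reaction types are Noyori–Ikariya transfer hydrogenation of 2-substituted chroman-4-ones with dynamic kinetic resolution by elimination-induced racemisation, and the domino transfer hydrogenation/deoxygenation of 7-hydroxy flavanones and isoflavanones through quinone methides.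

**Compound list**
1 | 2',4'-dihydroxy-6'-methoxyacetophenone | CC(=O)c1c(O)cc(O)cc1OC | starting material
2 | prenyl bromide (1-bromo-3-methylbut-2-ene) | CC(C)=CCBr | starting material
3 | 1-[2,4-dihydroxy-6-methoxy-3-(3-methylbut-2-en-1-yl)phenyl]ethan-1-one | CC(=O)c1c(O)c(CC=C(C)C)c(O)cc1OC | intermediate
4 | 3-hydroxy-5-methoxybenzaldehyde | COc1cc(O)cc(C=O)c1 | starting material
5 | aldol adduct, racemic 1-[2,4-dihydroxy-6-methoxy-3-(3-methylbut-2-en-1-yl)phenyl]-3-hydroxy-3-(3-hydroxy-5-methoxyphenyl)propan-1-one (not isolated) | COc1cc(O)cc(C(O)CC(=O)c2c(O)c(CC=C(C)C)c(O)cc2OC)c1 | intermediate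
6 | chalcone, (E)-1-[2,4-dihydroxy-6-methoxy-3-(3-methylbut-2-en-1-yl)phenyl]-3-(3-hydroxy-5-methoxyphenyl)prop-2-en-1-one | COc1cc(O)cc(/C=C/C(=O)c2c(O)c(CC=C(C)C)c(O)cc2OC)c1 | intermediate
7 | racemic flavanone, 7-hydroxy-2-(3-hydroxy-5-methoxyphenyl)-5-methoxy-8-(3-methylbut-2-en-1-yl)chroman-4-one, both enantiomers, interconverting through 6 (not isolated) | COc1cc(O)cc(C2CC(=O)c3c(OC)cc(O)c(CC=C(C)C)c3O2)c1 | intermediate
8 | cis-flavan-4-ol, (2R,4R)-2-(3-hydroxy-5-methoxyphenyl)-5-methoxy-8-(3-methylbut-2-en-1-yl)chromane-4,7-diol (not isolated) | COc1cc(O)cc([C@H]2C[C@@H](O)c3c(OC)cc(O)c(CC=C(C)C)c3O2)c1 | intermediate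
9 | para-quinone methide, (2R)-2-(3-hydroxy-5-methoxyphenyl)-5-methoxy-8-(3-methylbut-2-en-1-yl)-2,3-dihydro-7H-chromen-7-one (not isolated) | COc1cc(O)cc([C@H]2CC=C3C(OC)=CC(=O)C(CC=C(C)C)=C3O2)c1 | intermediate
10 | (2R)-2-(3-hydroxy-5-methoxyphenyl)-5-methoxy-8-(3-methylbut-2-en-1-yl)chroman-7-ol, that is (2R)-7,3'-dihydroxy-5,5'-dimethoxy-8-prenylflavan, CNP0389420.1 | COc1cc(O)cc([C@H]2CCc3c(OC)cc(O)c(CC=C(C)C)c3O2)c1 | target

**Step count**
Total steps: 3. Longest linear sequence: 3 (1 → 3 → 6 → 10).

**Steps most likely to fail, with fallbacks**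

Step 3 (highest risk). Four things can go wrong:
- Racemisation of 7 may be slower than reduction, so the yield stalls near 50% or the ee drops.
- The Ru hydride may reduce the C=C of the small standing amount of chalcone 6 to a dihydrochalcone.
- The ketone, hindered and electron-rich with oxygen at both ortho positions, may reduce slowly.
- Quinone methide 9 may tautomerise toward the prenyl side chain and close to a dimethylchromene.

The fallback sets out from 6 and separates ring closure from stereocontrol by a classical kinetic resolution with recycling. Chalcone 6 is closed with NaOAc in EtOH at reflux and racemic flavanone 7 is isolated. It is then treated with RuCl(p-cymene)[(R,R)-TsDPEN] in HCO2H/Et3N (5:2) and EtOAc at 40 °C, an acidic medium in which 7 neither opens nor racemises and no chalcone is present, and the reaction is stopped near 50% conversion. The (2R) half passes through 8 and 9 to the flavan, where the fallback comes back to the route at 10. The untouched (2S)-7-hydroxy-2-(3-hydroxy-5-methoxyphenyl)-5-methoxy-8-(3-methylbut-2-en-1-yl)chroman-4-one F7 is separated, racemised back to 7 with DBU in MeCN and resubmitted.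

Step 1 (regiochemistry and C- versus O-alkylation). If the 3-prenyl isomer is not the main product or cannot be separated, the fallback sets out from 1 and delivers the prenyl group intramolecularly.
- Compound 1 is O-alkylated at the non-chelated 4-OH with 3-chloro-3-methylbut-1-yne, DBU and CuCl2 (cat.) in MeCN at 0 °C, giving 1-[2-hydroxy-6-methoxy-4-(2-methylbut-3-yn-2-yloxy)phenyl]ethan-1-one F1.
- Semi-hydrogenation with H2 over Pd/CaCO3 poisoned with Pb(OAc)2 and quinoline in EtOAc gives 1-[2-hydroxy-6-methoxy-4-(2-methylbut-3-en-2-yloxy)phenyl]ethan-1-one F2.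
- Heating F2 in N,N-diethylaniline at 130 °C brings about the aromatic Claisen rearrangement. The [3,3] shift turns the 1,1-dimethylallyl ether into a normal prenyl group and is steered to C3 by the bond fixation of the chelated acetyl group. The fallback comes back to the route at 3.

Step 2 (condensation of unprotected polyphenols). If the polyanion is too insoluble or the aldol does not dehydrate, the fallback sets out from 3 and 4 and uses protected partners.
- Compound 3 with MeOCH2Cl and iPr2NEt in CH2Cl2 at 0 °C gives 1-[2-hydroxy-6-methoxy-4-(methoxymethoxy)-3-(3-methylbut-2-en-1-yl)phenyl]ethan-1-one F3; the chelated 2-OH stays free.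
- Compound 4 under the same conditions gives 3-methoxy-5-(methoxymethoxy)benzaldehyde F4.
- F3 and F4 in KOH, EtOH/H2O at 23 °C condense through the protected aldol adduct 1-[2-hydroxy-6-methoxy-4-(methoxymethoxy)-3-(3-methylbut-2-en-1-yl)phenyl]-3-hydroxy-3-[3-methoxy-5-(methoxymethoxy)phenyl]propan-1-one F5 (not isolated) to the protected chalcone (E)-1-[2-hydroxy-6-methoxy-4-(methoxymethoxy)-3-(3-methylbut-2-en-1-yl)phenyl]-3-[3-methoxy-5-(methoxymethoxy)phenyl]prop-2-en-1-one F6.
- Both acetals of F6 are removed with 3 M HCl in MeOH at 23 °C, and the fallback comes back to the route at 6.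

**Further compounds**
F1 | step 1 | 1-[2-hydroxy-6-methoxy-4-(2-methylbut-3-yn-2-yloxy)phenyl]ethan-1-one | CC(=O)c1c(O)cc(OC(C)(C)C#C)cc1OC
F2 | step 1 | 1-[2-hydroxy-6-methoxy-4-(2-methylbut-3-en-2-yloxy)phenyl]ethan-1-one | CC(=O)c1c(O)cc(OC(C)(C)C=C)cc1OC
F3 | step 2 | 1-[2-hydroxy-6-methoxy-4-(methoxymethoxy)-3-(3-methylbut-2-en-1-yl)phenyl]ethan-1-one | CC(=O)c1c(O)c(CC=C(C)C)c(OCOC)cc1OC
F4 | step 2 | 3-methoxy-5-(methoxymethoxy)benzaldehyde | COCOc1cc(OC)cc(C=O)c1
F5 | step 2 | racemic 1-[2-hydroxy-6-methoxy-4-(methoxymethoxy)-3-(3-methylbut-2-en-1-yl)phenyl]-3-hydroxy-3-[3-methoxy-5-(methoxymethoxy)phenyl]propan-1-one | COCOc1cc(OC)cc(C(O)CC(=O)c2c(O)c(CC=C(C)C)c(OCOC)cc2OC)c1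
F6 | step 2 | (E)-1-[2-hydroxy-6-methoxy-4-(methoxymethoxy)-3-(3-methylbut-2-en-1-yl)phenyl]-3-[3-methoxy-5-(methoxymethoxy)phenyl]prop-2-en-1-one | COCOc1cc(OC)cc(/C=C/C(=O)c2c(O)c(CC=C(C)C)c(OCOC)cc2OC)c1
F7 | step 3 | (2S)-7-hydroxy-2-(3-hydroxy-5-methoxyphenyl)-5-methoxy-8-(3-methylbut-2-en-1-yl)chroman-4-one | COc1cc(O)cc([C@@H]2CC(=O)c3c(OC)cc(O)c(CC=C(C)C)c3O2)c1
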